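**Assumption:** gibberellic acid (GA3), a bulk fermentation product sold by the major suppliers, counts as a commercially available starting material. The route is therefore a relay (semi)synthesis from GA3, not a de novo construction of the skeleton.

## Retrosynthetic overview

1. GA8 ⇐ GA5 by syn-dihydroxylation of the C2=C3 alkene from the β-face, anti to the 19,10-lactone bridge; this sets C2 and C3 together.
2. GA5 ⇐ GA3 by reductive 1,3-transposition of the allylic alcohol (3β-OH/Δ1 → Δ2): SN2' chlorination, then radical dechlorination, with the C7 acid masked as its methyl ester.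
3. Ring formation: none. Rings A–D, the γ-lactone and stereocentres C4, C5, C6, C8, C9, C10 and C13 are bought intact in GA3.

## Route

**Step 1**
Reactants: 1, gibberellic acid (GA3; 3β,13-dihydroxy-1,16-diene, 19,10α-lactone, 7-carboxylic acid)
Product: 2, GA3 methyl ester (C7 methyl ester)
Conditions: MeI, KHCO3, DMF, rt
Reagents that add atoms: methyl iodide, CI
Why: SN2 O-alkylation of the carboxylate under bicarbonate, mild enough to avoid base-induced allylic lactone rearrangement; no stereocentre is touched, and the acid is masked for the Appel step.

**Step 2**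
Reactants: 2, GA3 methyl ester
Product: 3, 1β-chloro-gibberellin A5 methyl ester (1β-Cl, Δ2, 13-OH, Δ16, lactone and ester intact)
Conditions: PPh3, CCl4, reflux
Reagents that add atoms: carbon tetrachloride, ClC(Cl)(Cl)Cl (Cl only)
Why: Appel activation of the 3β-OH; direct SN2 at neopentylic C3 is blocked by the lactone bridge, so chloride attacks C1 in a syn SN2' and moves the alkene to C2=C3. The bridgehead tertiary 13-OH is inert, the C1 configuration is erased in step 3, and any 3α-chloro-Δ1 isomer converges to the same allyl radical there.

**Step 3**
Reactants: 3, 1β-chloro-gibberellin A5 methyl ester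
Product: 4, gibberellin A5 methyl ester (Δ2, Δ16, 13-OH, lactone, methyl ester)
Conditions: Bu3SnH, AIBN (cat.), PhH, reflux
Reagents that add atoms: none
Why: radical-chain dehalogenation; Bu3Sn• abstracts the allylic chlorine and the C1–C2–C3 allyl radical should take hydrogen mainly at C1, leaving the Δ2 alkene. C1 becomes CH2, so no stereocentre is created, and the ester, lactone, 13-OH and exocyclic alkene are inert.

**Step 4**
Reactants: 4, gibberellin A5 methyl ester
Product: 5, gibberellin A5 (free C7 acid)
Conditions: n-PrSLi, HMPA, rt; then dilute HCl to pH 3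
Reagents that add atoms: none
Why: SN2 O-demethylation by a soft thiolate at the ester methyl carbon, which avoids hydroxide and leaves the γ-lactone closed. It is done before the 3-OH is installed, so retro-aldol epimerisation at C3 cannot occur.

**Step 5**
Reactants: 5, gibberellin A5
Product: 6, gibberellin A8 (2β,3β,13-triol; target)
Conditions: OsO4 (1.05 equiv), pyridine/THF, −20 → 0 °C; then aq. NaHSO3, rt
Reagents that add atoms: osmium tetroxide, O=[Os](=O)(=O)=O (both new O atoms)
Why: concerted [3+2] syn-dihydroxylation of the cis-disubstituted ring-A alkene from its open β (exo) face; the α-face is covered by the lactone bridge, so 2β-OH and 3β-OH are set together. The exocyclic C16=CH2 is expected to react more slowly (neopentylic, deactivated by the allylic tertiary OH), so limiting OsO4 should give ring-A selectivity.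

## Compound list

1 | Gibberellic acid (GA3) | C=C1C[C@]23C[C@@]1(O)CC[C@H]2[C@@]12C=C[C@H](O)[C@@](C)(C(=O)O1)[C@H]2[C@@H]3C(=O)O | starting material
2 | GA3 methyl ester | C=C1C[C@]23C[C@@]1(O)CC[C@H]2[C@@]12C=C[C@H](O)[C@@](C)(C(=O)O1)[C@H]2[C@@H]3C(=O)OC | intermediate
3 | 1β-Chloro-gibberellin A5 methyl ester | C=C1C[C@]23C[C@@]1(O)CC[C@H]2[C@@]12[C@H](Cl)C=C[C@@](C)(C(=O)O1)[C@H]2[C@@H]3C(=O)OC | intermediate
4 | Gibberellin A5 methyl ester | C=C1C[C@]23C[C@@]1(O)CC[C@H]2[C@@]12CC=C[C@@](C)(C(=O)O1)[C@H]2[C@@H]3C(=O)OC | intermediate
5 | Gibberellin A5 | C=C1C[C@]23C[C@@]1(O)CC[C@H]2[C@@]12CC=C[C@@](C)(C(=O)O1)[C@H]2[C@@H]3C(=O)O | intermediate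
6 | Gibberellin A8 | C=C1C[C@]23C[C@@]1(O)CC[C@H]2[C@@]12C[C@H](O)[C@H](O)[C@@](C)(C(=O)O1)[C@H]2[C@@H]3C(=O)O | target

## Summary

Total step count: 5
Longest linear sequence: 5 steps (fully linear from GA3)

Three steps most likely to fail:

1. **Step 5 (OsO4).** Competing dihydroxylation of the exocyclic C16=CH2 would give the 16,17-diol or a pentaol. Fallback: remove the competing alkene from the sequence. Cleave C16=CH2 of 2 to the 17-nor-16-ketone (OsO4/NaIO4; the deactivated Δ1 alkene is spared), run steps 2–3, dihydroxylate the only remaining alkene, protect the diol as an acetonide, reinstall the methylene by Wittig reaction (Ph3P=CH2), then deprotect.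

2. **Step 3 (Bu3SnH).** H-transfer at C3 instead of C1 would give the Δ1 isomer, and the allylic chloride may reduce sluggishly. Fallback: avoid the allyl radical. Oxidise 2 with MnO2 to the Δ1-3-ketone, form the tosylhydrazone and reduce it with catecholborane (Kabalka reductive 1,3-transposition), which delivers the Δ2 alkene regiospecifically and replaces steps 2–3.

3. **Step 2 (Appel SN2').** Elimination or lactone migration through an allyl cation, or poor conversion of the hindered alcohol, could intervene. Fallback: perform the transposition by a sigmatropic rather than ionic mechanism. Convert the 3β-OH to its O-thiocarbonyl (xanthate or imidazolide) derivative, let it undergo [3,3] rearrangement to the 1β-S-allyl thiocarbonate, and reduce that with Bu3SnH to 4.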